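**Numbering.** Compounds 1–14 are fixed by the steps and listed after them. Atom labels: arene C1–C6 (OH on C1 and C2, cyclopentyl on C3, bridge on C5), bridge carbons C7/C7', cyclopentane C1'–C5' (C1' quaternary stereocentre, C2' gem-dimethyl). The same labels apply to the symmetry-related half.

## Analysis of the target

Target 14 is a C2-symmetric bibenzyl: two catechol rings (ring A and its copy ring A', OH on C1 and C2) are joined through the C7–C7' ethane bridge at C5, and each carries at C3, ortho to the C2 hydroxyl and meta to the bridge, a 1,2,2-trimethylcyclopentyl ring (ring B, C1'–C5'). The only stereocentres are the two benzylic quaternary carbons C1' (methyl, aryl, C2', C5'), both S; each is flanked by the fully substituted C2', so every arm holds two adjacent quaternary carbons. The two C1' centres are nine bonds apart and cannot control one another, so each needs an external chiral influence, and the meso (R,S) isomer is a diastereomer of almost identical polarity. A quaternary centre cannot be corrected by epimerisation, and ring B has no heteroatom to direct its formation. The C3–C1' bond is the hardest bond: it joins an arene carbon with an ortho oxygen to a carbon that ends up between a methyl group and a gem-dimethyl carbon. Sensitive points are the catechols (air oxidation to ortho-quinones, hence methyl ethers until the end) and any carbocation at C2' or C1', where 1,2-methyl or 1,2-aryl shifts would scramble C1' without changing the constitution. The feature that invites a two-directional attack is the pair of symmetry-equivalent C3–C1' bonds on either side of the C7–C7' bond: C1' carries a methyl group and lies 1,3 to C3', so with a carbonyl at C3' both C1' centres become the β-carbons of two identical enones. The task is therefore to make two remote, hindered benzylic quaternary stereocentres of one configuration, and their gem-dimethyl neighbours, in few steps.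

## Retrosynthetic reasoning

**14 ⇒ 12.** The four O–H bonds are traced back to O–CH3 bonds. Methyl ethers are the smallest mask for the catechols, they survive every base, enolate and reduction step of the route, and they are the directing groups needed at the start. The forward reaction is a single global ether cleavage at the very end, so the air-sensitive catechol is never carried through a step.

**12 ⇒ 10 ⇒ 9 ⇒ 8.** A carbonyl is placed at C3' of each ring B (10); it is the handle that allows the two C2'–CH3 bonds to be cut back by enolate chemistry. A saturated C3' ketone would enolise toward C4', away from the hindered C2'. The C4'=C5' double bond of 9 and 8 therefore serves as the regiochemical device: in enone 8 the only sp3 α-carbon is C2', so exhaustive methylation can occur only there. Forward, this means methylation (8 to 9), hydrogenation (9 to 10) and a hydrazone-based deoxygenation (10 to 12), none of which passes through a cation near C1'.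

**8 ⇒ 6.** The C4'=C5' double bond is removed, leaving the saturated bis-ketone 6. Forward, a kinetic enolisation of 6 at the unhindered C4' followed by oxidation of the enolate has to give the enone. Enolisation on the C2' side cannot lead to an enone, because C1' carries no hydrogen.

**6 ⇒ 4 + two molecules of 5 (key disconnection).** Both C3–C1' bonds are cut at once, across the symmetry axis. This is the place to cut because the central C7–C7' bond is then already present in a trivial achiral core, and both stereocentres arise in one operation from one catalyst. The cyclopentane arrives as the simplest possible building block, enone 5. The forward reaction must add each aryl group of 4 to the β-carbon of 5 with catalyst-controlled facial selectivity, twice, with the ortho-methoxy group in place. Because the two additions are independent, the rare wrong-face addition ends up mainly in the meso diastereomer and not in the enantiomer of 6.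

**4 ⇒ 2.** The two C3–B bonds are cut back to C3–H. In 2 the C2 methoxy group is ortho to C3, and C3 is the only ortho position not flanked by the bridge, so a directed ortho-metalation should place the metal exactly where the ring B carbon has to go.

**2 ⇒ two molecules of 1.** The C7–C7' bond, the easiest bond of the molecule, is made first: it is cut into two identical benzylic halves, and the forward reaction is the reductive homocoupling of two molecules of the bulk benzylic chloride 1.

## Alternatives that were turned down

**Alternative 1:** (textbook) Cut the C7–C7' bond last. The monomer A1 would be made in enantioenriched form, brominated at its aryl methyl group to A2, and A2 would be homocoupled reductively to 12. It was turned down for three reasons. First, the aryl methyl of A1 sits on a ring with two methoxy-activated free positions, so radical bromination competes with nuclear bromination; the alternative is to carry an oxidised C7 handle through enolate, dehydrogenation and Wolff–Kishner chemistry. Second, the least demanding bond of the molecule would be formed at the end, on the most valuable material, by a coupling that also reduces A2 back to A1. Third, it gains nothing in stereocontrol (the statistics of pairing two halves are the same) and needs more operations, since every step before the coupling is run on twice the molar amount and the handle costs two further steps.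

**Alternative 2:** Cut C3–C1' with reversed polarity: a double palladium-catalysed asymmetric α-arylation of a ketone enolate (its second α-position blocked) by a 3,3'-dihalo derivative of 2 would give the bis(α-aryl ketone) A3. The carbonyl of A3 sits on C2' and would then be turned into the gem-dimethyl group. It was turned down for two reasons. Coupling at a tetrasubstituted enolate carbon with an ortho-substituted aryl halide is the weakest part of the scope of this reaction, and the blocking group costs steps on both sides. More seriously, the one-step conversion of the C2' carbonyl of A3 into CMe2 with Me2TiCl2 runs through a C2' carbocation next to C1'. A 1,2-methyl shift would give the tertiary benzylic C1' cation, and a 1,2-aryl shift would give the mirror-image skeleton; both return the same constitution with lost configuration. The cation-free detour (methylenation, cyclopropanation, hydrogenolysis) takes three steps, so nothing is saved.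

**Alternative 3:** Form C3–C1' by a double aromatic Claisen rearrangement with 1,3-chirality transfer. The bis(allyl aryl ether) A4, from a vanillin-type bisphenol and an enantioenriched cyclopentenol, would rearrange to the bisphenol A5, which already holds the C1'/C2' pair; hydrogenation and demethylation would finish. This is the shortest plan on paper, but it was turned down for three reasons. The new bond must form at a trisubstituted alkene carbon next to a quaternary carbon inside a cyclic transition state. A4 is a secondary allylic aryl ether whose ionisation gives a tertiary allyl cation, so thermal loss of the phenol (elimination to a diene) or a 1,3-shift should outrun the rearrangement. Making A4 by a substitution at the same labile allylic carbon risks transposition and loss of configuration.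

Key step: step 3

**Assumption (chemistry).** The (R,R)-antipode of the bisoxazoline ligand is taken to deliver the S configuration at C1'; if the sense of induction is the opposite, the (S,S)-ligand is used with no other change. Compound 1 is taken as commercial.

## Route

**Step 1**
Reactants: 1 4-(chloromethyl)-1,2-dimethoxybenzene (veratryl chloride; 2 equiv, two molecules are joined to each other)
Product: 2 1,2-bis(3,4-dimethoxyphenyl)ethane
Conditions: NiCl2(PPh3)2 (5 mol%), Zn dust (1.2 equiv), Et4NI (20 mol%), THF, 50 °C
Reagents that add atoms: veratryl chloride (second molecule of 1), COc1ccc(CCl)cc1OC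
Why: Nickel-catalysed reductive homocoupling (Wurtz type) of a benzylic chloride, in which two molecules of 1 each give up chloride and are joined at their benzylic carbons; zinc reduces the divalent nickel salt to zerovalent nickel, which activates the benzylic C–Cl bond, and zinc takes up both chlorides. No stereocentre is formed.

**Step 2**
Reactants: 2 1,2-bis(3,4-dimethoxyphenyl)ethane
Product: 4 [ethane-1,2-diylbis(2,3-dimethoxy-5,1-phenylene)]diboronic acid, via 1,2-bis(3-lithio-4,5-dimethoxyphenyl)ethane 3 (not isolated)
Conditions: n-BuLi (3.0 equiv), TMEDA (3.0 equiv), Et2O, 0 °C to rt; B(OiPr)3 (4 equiv), −78 °C to rt; 1 M HCl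
Reagents that add atoms: triisopropyl borate, CC(C)OB(OC(C)C)OC(C)C; water, O
Why: Directed ortho-metalation followed by borate quench; the C2 methoxy group directs lithium to C3, the ortho position next to a hydrogen, whereas C6 is shielded by the bridge carbon C5. Each ring reacts independently; acid hydrolysis should give the free bis(boronic acid).

**Step 3**
Reactants: 4 [ethane-1,2-diylbis(2,3-dimethoxy-5,1-phenylene)]diboronic acid; 5 3-methylcyclopent-2-en-1-one (8 equiv)
Product: 6 (3S,3'S)-3,3'-[ethane-1,2-diylbis(2,3-dimethoxy-5,1-phenylene)]bis(3-methylcyclopentan-1-one)
Conditions: PdCl2 (10 mol%), (R,R)-PhBOX [2,2'-(propane-2,2-diyl)bis((4R)-4-phenyl-4,5-dihydrooxazole)] (12 mol%), AgSbF6 (40 mol%), MeOH/H2O 9:1, 40 °C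
Reagents that add atoms: none
Why: Each C3–B bond should transmetalate to the cationic divalent palladium–bisoxazoline complex, the aryl–palladium species coordinates 5, migratory insertion delivers the aryl group to the β-carbon (the future C1') and water protonates the palladium enolate, so palladium stays divalent throughout. The closest known reaction type is the palladium-catalysed enantioselective conjugate addition of arylboronic acids to 3-methylcyclopent-2-enone, whose scope includes ortho-alkoxy arylboronic acids of this 2,3-dialkoxy-5-alkyl pattern; here it is run at both ends of one molecule. No ring is closed; the step forms both C3–C1' bonds and joins three components around the bibenzyl core. Each C1' stereocentre is set by catalyst control, the phenyl groups of the C2-symmetric ligand differentiating the enone faces in the insertion step. The two sites are nine bonds apart and react independently, so a per-event selectivity of s to 1 should give the (S,S) and (R,R) products in a ratio of s squared to 1, with the errors collected in the meso diastereomer. The step needs insertion to win over protonolysis of the aryl–palladium bond; the large excess of 5 serves this, because insertion is first order in enone. Heck-type β-hydride elimination is excluded by the structure, since after insertion palladium sits on C2' and the neighbouring C1' has no hydrogen.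

**Step 4**
Reactants: 6 (3S,3'S)-bis(3-aryl-3-methylcyclopentanone)
Product: 8 (4R,4'R)-4,4'-[ethane-1,2-diylbis(2,3-dimethoxy-5,1-phenylene)]bis(4-methylcyclopent-2-en-1-one), via dilithium bis(cyclopent-1-en-1-olate) 7 (not isolated)
Conditions: LDA (2.4 equiv), THF, −78 °C; PhS(Cl)=NtBu (2.6 equiv), −78 °C
Reagents that add atoms: none
Why: Kinetic deprotonation should occur at C4', remote from the quaternary C1', and the Mukaiyama dehydrogenation (attack of the enolate on sulfur, then syn-elimination) should give the C4'=C5' enone at low temperature. An enolate formed on the C2' side cannot eliminate, so no isomeric enone can arise. The spatial arrangement at C1' is untouched; the descriptor changes from S to R only through the priority rules.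

**Step 5**
Reactants: 8 (4R,4'R)-bis(4-aryl-4-methylcyclopent-2-enone)
Product: 9 (4R,4'R)-4,4'-[ethane-1,2-diylbis(2,3-dimethoxy-5,1-phenylene)]bis(4,5,5-trimethylcyclopent-2-en-1-one)
Conditions: KOtBu (6 equiv), MeI (12 equiv), THF, 0 °C to rt
Reagents that add atoms: iodomethane, CI
Why: Exhaustive enolate C-methylation: C2' is the only sp3 α-carbon of the enone and γ-deprotonation is impossible at the quaternary C1', so all four methyl groups can only go to C2'. The planar cross-conjugated dienolate is approached by the small electrophile anti to the aryl group in both methylations. Product 9 has no enolisable position left.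

**Step 6**
Reactants: 9 (4R,4'R)-bis(4-aryl-4,5,5-trimethylcyclopent-2-enone)
Product: 10 (3R,3'R)-3,3'-[ethane-1,2-diylbis(2,3-dimethoxy-5,1-phenylene)]bis(2,2,3-trimethylcyclopentan-1-one)
Conditions: H2 (1 atm), Pd/C (10 wt% palladium on carbon), EtOAc, rt
Reagents that add atoms: none
Why: Heterogeneous catalytic hydrogenation of the cis-disubstituted enone double bond; the hindered ketone, the aryl ethers and the quaternary benzylic carbon are inert under these conditions.

**Step 7**
Reactants: 10 (3R,3'R)-bis(3-aryl-2,2,3-trimethylcyclopentanone)
Product: 12 1,1'-(ethane-1,2-diyl)bis{3,4-dimethoxy-5-[(1S)-1,2,2-trimethylcyclopentyl]benzene}, via bis(hydrazone) 11 (not isolated)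
Conditions: N2H4·H2O (excess), KOH, diethylene glycol, 130 °C, then distil to 200 °C, under N2
Reagents that add atoms: none
Why: Wolff–Kishner reduction in the Huang-Minlon variant, the standard deoxygenation of 2,2,3-trisubstituted cyclopentanones of the cuparenone type. The mechanism is anionic, so no cation arises next to C1' and the stereocentre cannot migrate or racemise.

**Step 8**
Reactants: 12 1,1'-(ethane-1,2-diyl)bis{3,4-dimethoxy-5-[(1S)-1,2,2-trimethylcyclopentyl]benzene}
Product: 14 5,5'-(ethane-1,2-diyl)bis{3-[(1S)-1,2,2-trimethylcyclopentyl]benzene-1,2-diol}, via bis(2-bromo-1,3,2-benzodioxaborole) 13 (not isolated)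
Conditions: BBr3 (6 equiv), CH2Cl2, −78 °C to rt; degassed H2O, 0 °C; work-up under argon
Reagents that add atoms: none
Why: Lewis-acid cleavage of the four aryl methyl ethers; each catechol is held as a cyclic bromoborate until hydrolysis. The step should leave the quaternary aryl–alkyl bond intact at low temperature, and running it last keeps the oxidation-sensitive catechol out of all other steps.

## Compound list

1 | 4-(chloromethyl)-1,2-dimethoxybenzene | COc1ccc(CCl)cc1OC | starting material
2 | 1,2-bis(3,4-dimethoxyphenyl)ethane | COc1ccc(CCc2ccc(OC)c(OC)c2)cc1OC | intermediate
3 | 1,2-bis(3-lithio-4,5-dimethoxyphenyl)ethane | [Li]c1cc(CCc2cc([Li])c(OC)c(OC)c2)cc(OC)c1OC | intermediate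
4 | [ethane-1,2-diylbis(2,3-dimethoxy-5,1-phenylene)]diboronic acid | OB(O)c1cc(CCc2cc(B(O)O)c(OC)c(OC)c2)cc(OC)c1OC | intermediate
5 | 3-methylcyclopent-2-en-1-one | CC1=CC(=O)CC1 | starting material
6 | (3S,3'S)-3,3'-[ethane-1,2-diylbis(2,3-dimethoxy-5,1-phenylene)]bis(3-methylcyclopentan-1-one) | C[C@]1(c2cc(CCc3cc(OC)c(OC)c([C@@]4(C)CCC(=O)C4)c3)cc(OC)c2OC)CCC(=O)C1 | intermediate
7 | dilithium bis(cyclopent-1-en-1-olate) of 6 (enolised toward C4', both C1' as in 6) | C[C@]1(c2cc(CCc3cc(OC)c(OC)c([C@@]4(C)CC=C(O[Li])C4)c3)cc(OC)c2OC)CC=C(O[Li])C1 | intermediate
8 | (4R,4'R)-4,4'-[ethane-1,2-diylbis(2,3-dimethoxy-5,1-phenylene)]bis(4-methylcyclopent-2-en-1-one) | C[C@]1(c2cc(CCc3cc(OC)c(OC)c([C@@]4(C)C=CC(=O)C4)c3)cc(OC)c2OC)C=CC(=O)C1 | intermediate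
9 | (4R,4'R)-4,4'-[ethane-1,2-diylbis(2,3-dimethoxy-5,1-phenylene)]bis(4,5,5-trimethylcyclopent-2-en-1-one) | C[C@]1(c2cc(CCc3cc(OC)c(OC)c([C@@]4(C)C=CC(=O)C4(C)C)c3)cc(OC)c2OC)C=CC(=O)C1(C)C | intermediate
10 | (3R,3'R)-3,3'-[ethane-1,2-diylbis(2,3-dimethoxy-5,1-phenylene)]bis(2,2,3-trimethylcyclopentan-1-one) | C[C@]1(c2cc(CCc3cc(OC)c(OC)c([C@@]4(C)CCC(=O)C4(C)C)c3)cc(OC)c2OC)CCC(=O)C1(C)C | intermediate
11 | bis(hydrazone) of 10 (C1' centres unchanged) | C[C@]1(c2cc(CCc3cc(OC)c(OC)c([C@@]4(C)CCC(=NN)C4(C)C)c3)cc(OC)c2OC)CCC(=NN)C1(C)C | intermediate
12 | 1,1'-(ethane-1,2-diyl)bis{3,4-dimethoxy-5-[(1S)-1,2,2-trimethylcyclopentyl]benzene} | C[C@]1(c2cc(CCc3cc(OC)c(OC)c([C@@]4(C)CCCC4(C)C)c3)cc(OC)c2OC)CCCC1(C)C | intermediate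
13 | bis(2-bromo-1,3,2-benzodioxaborole) of 14 (each catechol as cyclic bromoborate, both C1' S) | C[C@]1(c2cc(CCc3cc4OB(Br)Oc4c([C@@]5(C)CCCC5(C)C)c3)cc6OB(Br)Oc26)CCCC1(C)C | intermediate
14 | 5,5'-(ethane-1,2-diyl)bis{3-[(1S)-1,2,2-trimethylcyclopentyl]benzene-1,2-diol} | CC1(C)CCC[C@]1(C)c1cc(CCc2cc(O)c(O)c([C@@]3(C)CCCC3(C)C)c2)cc(O)c1O | target

## Step count and least certain steps

Total step count: 8. Longest linear sequence: 8 steps (1 to 14); 5 enters at step 3.

**Step 3 (key step).** Two things are most likely to go wrong. Protonolysis of one aryl–boron or aryl–palladium bond may occur before the hindered insertion, so that one arm is lost and the two-fold addition stays incomplete. The ortho-methoxy group may also erode facial selectivity, which would raise the share of the meso diastereomer; this isomer is hard to remove because the two centres are remote. Crystallisation of 12 or chromatography on a chiral phase is then the place to purify. The fallback sets out from 3, generated from 2 as in step 2, and changes the bond that is formed in the stereodetermining event. Addition of 3 to 3-ethoxycyclopent-2-en-1-one and acidic work-up (Stork–Danheiser sequence) should give 3,3'-[ethane-1,2-diylbis(2,3-dimethoxy-5,1-phenylene)]bis(cyclopent-2-en-1-one) F1. A copper-catalysed enantioselective conjugate addition of AlMe3 (copper thiophene-2-carboxylate as the monovalent copper source, a chiral phosphoramidite, Et2O, −30 °C) then creates each C1' centre by C–CH3 bond formation, and the route is rejoined at 6.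

**Step 2.** Metalation may lose regiocontrol (attack at C6 or at the benzylic C7), or the second lithiation may stay incomplete because the monolithio species aggregates. This cannot be repaired from a compound of the route, since the ring positions are fixed in 2. The fallback therefore sets out from commercial 3-bromo-4,5-dimethoxybenzaldehyde F2, in which the halogen already marks C3. McMurry coupling (TiCl4, Zn, THF, reflux) should give (E)-1,2-bis(3-bromo-4,5-dimethoxyphenyl)ethene F3. Diimide reduction (TsNHNH2, NaOAc, aqueous THF, reflux) should give 1,2-bis(3-bromo-4,5-dimethoxyphenyl)ethane F4. Bromine–lithium exchange (n-BuLi, THF, −78 °C) comes back to the route at 3, which is borylated as in step 2.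

**Step 5.** The second methylation at C2' has to build a quaternary carbon next to C1'. Stalling at the monomethyl stage or O-methylation of the dienolate would give mixtures, because four C–C bonds must form in one flask. The fallback sets out from 6 and replaces the double bond by a classical blocking group. Formylation at C4' (HCO2Et, NaH) should give the bis(hydroxymethylene) ketone F5. Treatment with n-BuSH and TsOH should give the bis(n-butylthiomethylene) ketone F6. KOtBu and MeI then dimethylate C2' to F7, and KOH in diethylene glycol at 120 °C removes the blocking group. The route is rejoined at 10.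

**Step 7.** Hydrazone formation at the C3' carbonyl, which is flanked by the gem-dimethyl carbon, may be slow, so that azine formation or partial ether cleavage by hot alkali takes over. The fallback sets out from 10. Reduction with LiAlH4 should give the diol F8, and NaH, CS2 and MeI convert it to the bis(S-methyl xanthate) F9. Barton–McCombie deoxygenation (Bu3SnH, AIBN, toluene, reflux) comes back to the route at 12.

## Further compounds

F1 | step 3 | 3,3'-[ethane-1,2-diylbis(2,3-dimethoxy-5,1-phenylene)]bis(cyclopent-2-en-1-one) | O=C1CCC(c2cc(CCc3cc(OC)c(OC)c(C4=CC(=O)CC4)c3)cc(OC)c2OC)=C1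
F2 | step 2 | 3-bromo-4,5-dimethoxybenzaldehyde (commercial) | O=Cc1cc(OC)c(OC)c(Br)c1
F3 | step 2 | (E)-1,2-bis(3-bromo-4,5-dimethoxyphenyl)ethene | COc1cc(/C=C/c2cc(OC)c(OC)c(Br)c2)cc(Br)c1OC
F4 | step 2 | 1,2-bis(3-bromo-4,5-dimethoxyphenyl)ethane | COc1cc(CCc2cc(OC)c(OC)c(Br)c2)cc(Br)c1OC
F5 | step 5 | bis(C4'-hydroxymethylene) derivative of 6 | C[C@]1(c2cc(CCc3cc(OC)c(OC)c([C@@]4(C)CC(=CO)C(=O)C4)c3)cc(OC)c2OC)CC(=CO)C(=O)C1
F6 | step 5 | bis(C4'-n-butylthiomethylene) derivative of 6 | C[C@]1(c2cc(CCc3cc(OC)c(OC)c([C@@]4(C)CC(=CSCCCC)C(=O)C4)c3)cc(OC)c2OC)CC(=CSCCCC)C(=O)C1
F7 | step 5 | bis(C4'-n-butylthiomethylene) derivative of 10 | C[C@]1(c2cc(CCc3cc(OC)c(OC)c([C@@]4(C)CC(=CSCCCC)C(=O)C4(C)C)c3)cc(OC)c2OC)CC(=CSCCCC)C(=O)C1(C)C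
F8 | step 7 | diol from reduction of 10 (carbinol centres as a mixture, C1' as in 10) | C[C@]1(c2cc(CCc3cc(OC)c(OC)c([C@@]4(C)CCC(O)C4(C)C)c3)cc(OC)c2OC)CCC(O)C1(C)C
F9 | step 7 | bis(S-methyl xanthate) of F8 | C[C@]1(c2cc(CCc3cc(OC)c(OC)c([C@@]4(C)CCC(OC(=S)SC)C4(C)C)c3)cc(OC)c2OC)CCC(OC(=S)SC)C1(C)C
A1 | alternative 1 | 1,2-dimethoxy-5-methyl-3-[(1S)-1,2,2-trimethylcyclopentyl]benzene | C[C@]1(c2cc(C)cc(OC)c2OC)CCCC1(C)C
A2 | alternative 1 | 5-(bromomethyl)-1,2-dimethoxy-3-[(1S)-1,2,2-trimethylcyclopentyl]benzene | C[C@]1(c2cc(CBr)cc(OC)c2OC)CCCC1(C)C
A3 | alternative 2 | (2R,2'R)-2,2'-[ethane-1,2-diylbis(2,3-dimethoxy-5,1-phenylene)]bis(2-methylcyclopentan-1-one) | C[C@]1(c2cc(CCc3cc(OC)c(OC)c([C@@]4(C)CCCC4=O)c3)cc(OC)c2OC)CCCC1=O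
A4 | alternative 3 | 1,2-bis{3-methoxy-4-[(1S)-3,4,4-trimethylcyclopent-2-en-1-yl]oxyphenyl}ethane | COc1cc(CCc2ccc(O[C@@H]3C=C(C)C(C)(C)C3)c(OC)c2)ccc1O[C@@H]1C=C(C)C(C)(C)C1
A5 | alternative 3 | 4,4'-(ethane-1,2-diyl)bis{2-methoxy-6-[(1S)-1,5,5-trimethylcyclopent-2-en-1-yl]phenol} | C[C@]1(c2cc(CCc3cc(OC)c(O)c([C@@]4(C)C=CCC4(C)C)c3)cc(OC)c2O)C=CCC1(C)C
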